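**Plan**

1. Retrosynthesis: the three O–S bonds (3-O, 5-O, 4'-O) and the 3'-O–CH2Ph bond are cut first (→ 3'-O-benzylrhamnetin 7), then the C2–C1' bond between pyranone ring C and ring B (→ 3-hydroxychromone 5 + phenol 6), last the C3–O and O1–C2/C2=C3 bonds of ring C (→ acetophenone 1).
2. Enabling feature: C2 of the pyranone ring in 5 is the β-carbon of the C3–OH enol (O1–C2=C3–OH), and the future C1' of 2-(benzyloxy)phenol 6 is the carbon para to its free OH. Both are nucleophilic C–H carbons, so an anodic dehydrogenative coupling can join them without halide or boron handles and gives the flavonol at its final oxidation level.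
3. The benzyl ether of 6 marks 3'-O before the coupling, so afterwards exactly the three oxygens to be sulfated (3, 5, 4') are free.
4. Forward order: ring A is bought in 1; ring C is closed (step 1) and hydroxylated at C3 (step 2); ring B is attached by the anodic coupling (step 3); trisulfation (step 4); hydrogenolysis and release of the acid form (step 5).
5. Stereochemistry: the target has no stereocentre and is achiral, so none has to be set.

Key step: step 3

Remark: the target is drawn as the free tris(hydrogen sulfate) and is taken literally; the sulfates are carried as triethylammonium salts and the acid form is released last on a cold H+ resin and freeze-dried at once, because aryl hydrogen sulfates hydrolyse autocatalytically.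

**Route**

Step 1
Reactants: 1 2',6'-dihydroxy-4'-methoxyacetophenone
Product: 3 5-hydroxy-7-methoxy-4H-chromen-4-one, via enaminone 2 (not isolated)
Conditions: DMF-DMA (1.5 equiv), toluene, 80 °C; then AcOH, 100 °C
Reagents that add atoms: N,N-dimethylformamide dimethyl acetal, COC(OC)N(C)C
Why: Condensation of the acetyl CH3 with the amide acetal should give the vinylogous amide, and acid-promoted addition–elimination of an ortho OH with loss of dimethylamine closes the pyranone ring (enaminone chromone synthesis); the two ortho hydroxyls are equivalent, so only one chromone can form.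

Step 2
Reactants: 3 5-hydroxy-7-methoxy-4H-chromen-4-one
Product: 5 3,5-dihydroxy-7-methoxy-4H-chromen-4-one, via epoxide 4 (not isolated)
Conditions: DMDO (2–3 equiv, acetone), CH2Cl2, 0 °C to rt; then p-TsOH·H2O (cat.), CH2Cl2, rt
Reagents that add atoms: dimethyldioxirane, CC1(C)OO1
Why: Dimethyldioxirane should epoxidise the C2=C3 bond of the chromone under neutral conditions that leave the chelated 5-OH alone, and acid then opens the epoxide at C2 (oxocarbenium ion stabilised by O1) with loss of the C3 proton to give the 3-hydroxy-4-pyranone (epoxidation/isomerisation route to 3-hydroxychromones).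

Step 3
Reactants: 5 3,5-dihydroxy-7-methoxy-4H-chromen-4-one (2.5 equiv, excess recovered), 6 2-(benzyloxy)phenol
Product: 7 2-[3-(benzyloxy)-4-hydroxyphenyl]-3,5-dihydroxy-7-methoxy-4H-chromen-4-one (3'-O-benzylrhamnetin)
Conditions: undivided cell, BDD anode, Pt cathode, Bu3MeN·O3SOMe (0.1 M), HFIP, 40 °C, 5 mA cm−2, 2.0–2.2 F per mol of 6
Reagents that add atoms: none
Why: Proposed new method: phenol 6, the more easily oxidised partner, should be oxidised at the anode to an HFIP-solvated phenoxyl radical/phenoxonium species whose carbon para to oxygen is attacked by C2 of 5, the β-carbon of the C3–OH enol of the pyranone ring, and a second electron transfer with loss of two protons returns both partners to their aromatic forms as flavonol 7 while HFIP is reduced to H2 at the cathode; if the enol were oxidised first, attack of the para carbon of 6 on its C2 radical cation would lead to the same bond. The closest known reaction types are the anodic dehydrogenative phenol–arene cross-coupling on BDD in HFIP, the anodic oxidation of catechols in the presence of 4-hydroxycoumarin-type C–H acids, and the Mannich and aldol substitutions of 3-hydroxychromones and kojic acid at this same carbon. No ring is closed and no stereocentre is created. The step needs site selectivity in both partners: in 5, attack through C2 leaves a C3 oxocarbenium ion stabilised by the enol oxygen and keeps ring A aromatic, whereas C6 or C8 of the carbonyl-deactivated, chelated ring A would have to be dearomatised; in 6, OH outranks OBn as the directing group and the position para to it carries the largest spin density and is unhindered, which puts OBn at 3' and OH at 4'. It also needs chemoselectivity against homo-coupling of 6 and against further oxidation of 7, which the excess of 5, the hydrogen-bond shielding by HFIP and a charge limited to about 2 F per mol of 6 are meant to secure.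

Step 4
Reactants: 7 3'-O-benzylrhamnetin
Product: 8 tris(triethylammonium) 3'-O-benzylrhamnetin 3,5,4'-tri-O-sulfate
Conditions: SO3·NEt3 (15 equiv), MeCN, microwave, 100 °C; Sephadex LH-20 (MeOH)
Reagents that add atoms: sulfur trioxide–triethylamine complex, CC[N+](CC)(CC)S(=O)(=O)[O-]
Why: O-Sulfonation of phenolic and enolic OH by a sulfur trioxide–amine complex should occur at all three free hydroxyls, the hydrogen-bonded 5-OH being the slowest site and driven to completion by the large excess of reagent under microwave heating, while the benzyl ether keeps 3'-O unsulfated.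

Step 5
Reactants: 8 tris(triethylammonium) 3'-O-benzylrhamnetin 3,5,4'-tri-O-sulfate
Product: 10 rhamnetin 3,5,4'-tri-O-sulfate (acid form), via triethylammonium salt 9 (not isolated)
Conditions: H2 (1 atm), 10% Pd/C, MeOH–H2O, rt; filter; Dowex 50WX8 (H+ form), H2O, 0 °C; freeze-dry
Reagents that add atoms: none
Why: Catalytic hydrogenolysis should cleave the benzyl aryl ether while aryl sulfate monoester salts and the chromone C2=C3 bond are not reduced under these conditions (the fully protonated triethylammonium ions leave no free amine to poison Pd), and cation exchange on the cold H+ resin then gives the acid form.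

**Compound list**

1 | 2',6'-dihydroxy-4'-methoxyacetophenone | CC(=O)c1c(O)cc(OC)cc1O | starting material
2 | (E)-3-(dimethylamino)-1-(2,6-dihydroxy-4-methoxyphenyl)prop-2-en-1-one (enaminone) | CN(C)/C=C/C(=O)c1c(O)cc(OC)cc1O | intermediate
3 | 5-hydroxy-7-methoxy-4H-chromen-4-one | COc1cc(O)c2c(=O)ccoc2c1 | intermediate
4 | 5-hydroxy-7-methoxy-2,3-epoxychroman-4-one (racemic, cis-fused epoxide; one enantiomer drawn) | COc1cc(O)c2C(=O)[C@@H]3O[C@@H]3Oc2c1 | intermediate
5 | 3,5-dihydroxy-7-methoxy-4H-chromen-4-one | COc1cc(O)c2c(=O)c(O)coc2c1 | intermediate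
6 | 2-(benzyloxy)phenol (catechol monobenzyl ether) | Oc1ccccc1OCc1ccccc1 | starting material
7 | 2-[3-(benzyloxy)-4-hydroxyphenyl]-3,5-dihydroxy-7-methoxy-4H-chromen-4-one (3'-O-benzylrhamnetin) | COc1cc(O)c2c(=O)c(O)c(-c3ccc(O)c(OCc4ccccc4)c3)oc2c1 | intermediate
8 | tris(triethylammonium) 3'-O-benzylrhamnetin 3,5,4'-tri-O-sulfate | COc1cc(OS(=O)(=O)[O-])c2c(=O)c(OS(=O)(=O)[O-])c(-c3ccc(OS(=O)(=O)[O-])c(OCc4ccccc4)c3)oc2c1.CC[NH+](CC)CC.CC[NH+](CC)CC.CC[NH+](CC)CC | intermediate
9 | tris(triethylammonium) rhamnetin 3,5,4'-tri-O-sulfate | COc1cc(OS(=O)(=O)[O-])c2c(=O)c(OS(=O)(=O)[O-])c(-c3ccc(OS(=O)(=O)[O-])c(O)c3)oc2c1.CC[NH+](CC)CC.CC[NH+](CC)CC.CC[NH+](CC)CC | intermediate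
10 | rhamnetin 3,5,4'-tri-O-sulfate (acid form; no stereocentre) | COc1cc(OS(=O)(=O)O)c2c(=O)c(OS(=O)(=O)O)c(-c3ccc(OS(=O)(=O)O)c(O)c3)oc2c1 | target

**Step count**

Total steps: 5. Longest linear sequence: 5 (1 → 3 → 5 → 7 → 8 → 10); phenol 6 enters in step 3.

**Steps most likely to fail**

1. Step 3 (proposed new method). What may go wrong: further anodic oxidation of the newly formed electron-rich flavonol, homo-coupling of the phenoxyl radicals, or O–C instead of C–C bond formation. Fallback, from 6 and 3 back to 7, by known chemistry: 6 is brominated para to the free OH (NBS, MeCN, 0 °C) to 4-bromo-2-(benzyloxy)phenol F1. This is protected (MOMCl, i-Pr2NEt, CH2Cl2) as 2-(benzyloxy)-4-bromo-1-(methoxymethoxy)benzene F2 and converted (n-BuLi, B(Oi-Pr)3, THF, −78 °C; aq NH4Cl) into [3-(benzyloxy)-4-(methoxymethoxy)phenyl]boronic acid F3. A Pd(II)-catalysed oxidative Heck-type C2 arylation of chromone 3 with F3 (Pd(TFA)2 cat., Cu(OAc)2 or O2, DMF, 60–80 °C) should give 2-[3-(benzyloxy)-4-(methoxymethoxy)phenyl]-5-hydroxy-7-methoxy-4H-chromen-4-one F4. Epoxidation with DMDO to the flavone epoxide F5, then HCl/MeOH, which isomerises the epoxide to the 3-hydroxyflavone and removes the MOM group in the same operation, returns to 7.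

2. Step 4. What may go wrong: incomplete sulfation at the hydrogen-bonded 5-OH, giving mixtures of di- and trisulfated salts that are hard to separate, and loss of the enol 3-sulfate during work-up. Fallback, from 7 back to 10, through neutral, chromatographable sulfate diesters: 7 is treated with 2,2,2-trichloroethyl chlorosulfate (Et3N, DMAP, THF) to give 3'-O-benzylrhamnetin 3,5,4'-tris(2,2,2-trichloroethyl sulfate) F6, purified on silica gel. Pd/C with HCO2NH4 in MeOH then removes the three trichloroethyl groups and the benzyl group together to give tris(ammonium) rhamnetin 3,5,4'-tri-O-sulfate F7, which the cold H+ resin converts into 10.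

3. Step 2. What may go wrong: oxidation of the phenolic, electron-rich ring A by the dioxirane, sluggish epoxidation of the electron-poor C2=C3 bond, or ring opening of the epoxide competing with its isomerisation. Fallback, from 3 back to 5, by α-nitrosation of the saturated ketone: 3 is hydrogenated (H2, Pd/C, EtOAc) to 5-hydroxy-7-methoxychroman-4-one F1-type chromanone F8. Isoamyl nitrite/HCl in EtOH gives 3-(hydroxyimino)-5-hydroxy-7-methoxychroman-4-one F9. Acid hydrolysis of the oxime (aq H2SO4/AcOH) gives the 3,4-dione, which enolises to 5.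

**Further compounds**

F1 | step 3 | 4-bromo-2-(benzyloxy)phenol | Oc1ccc(Br)cc1OCc1ccccc1
F2 | step 3 | 2-(benzyloxy)-4-bromo-1-(methoxymethoxy)benzene | COCOc1ccc(Br)cc1OCc1ccccc1
F3 | step 3 | [3-(benzyloxy)-4-(methoxymethoxy)phenyl]boronic acid | COCOc1ccc(B(O)O)cc1OCc1ccccc1
F4 | step 3 | 2-[3-(benzyloxy)-4-(methoxymethoxy)phenyl]-5-hydroxy-7-methoxy-4H-chromen-4-one | COCOc1ccc(-c2cc(=O)c3c(O)cc(OC)cc3o2)cc1OCc1ccccc1
F5 | step 3 | 2-[3-(benzyloxy)-4-(methoxymethoxy)phenyl]-5-hydroxy-7-methoxy-2,3-epoxychroman-4-one (racemic, cis-fused; one enantiomer drawn) | COc1cc(O)c2C(=O)[C@@H]3O[C@]3(c4ccc(OCOC)c(OCc5ccccc5)c4)Oc2c1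
F6 | step 4 | 3'-O-benzylrhamnetin 3,5,4'-tris(2,2,2-trichloroethyl sulfate) | COc1cc(OS(=O)(=O)OCC(Cl)(Cl)Cl)c2c(=O)c(OS(=O)(=O)OCC(Cl)(Cl)Cl)c(-c3ccc(OS(=O)(=O)OCC(Cl)(Cl)Cl)c(OCc4ccccc4)c3)oc2c1
F7 | step 4 | tris(ammonium) rhamnetin 3,5,4'-tri-O-sulfate | COc1cc(OS(=O)(=O)[O-])c2c(=O)c(OS(=O)(=O)[O-])c(-c3ccc(OS(=O)(=O)[O-])c(O)c3)oc2c1.[NH4+].[NH4+].[NH4+]
F8 | step 2 | 5-hydroxy-7-methoxychroman-4-one | COc1cc(O)c2C(=O)CCOc2c1
F9 | step 2 | 3-(hydroxyimino)-5-hydroxy-7-methoxychroman-4-one (oxime geometry not defined) | COc1cc(O)c2C(=O)C(=NO)COc2c1
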